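**Retrosynthetic overview**
1. Selaginellin 22 comes from carbinol 21 in one acid step: four MOM ethers and one TBS ether fall off and the carbinol dehydrates to the quinone methide.
2. 21 comes from double addition of 4-(methoxymethoxy)phenyllithium to the hindered methyl ester of 16; the CH2OH arm comes from the unhindered ester of diester 12 (selective saponification, then reduction).
3. 12 comes from Sonogashira coupling of aryl triflate 10 (made from phenol 9) with arylacetylene 11.
4. Key C–C bond: intermolecular Michael addition of dimethyl 3-oxopentanedioate 6 to aryl ethynyl ketone 5, followed in the same flask by intramolecular aldol condensation and aromatisation to 2-hydroxyisophthalate 9.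
5. Ring order: the central benzene ring is the only ring built (step 4). The four outer six-membered rings are bought (4-hydroxybenzaldehyde, 4-bromophenol); one of them becomes the cyclohexadienone in the last step.

Assumption: the target SMILES has no stereocentre and no stereodefined double bond (the methide carbon carries two para-oxygenated rings that exchange roles by tautomerism), so there is no enantiomer to select and no stereocontrol is needed.

**Route**

Step 1
Reactants: 1 4-hydroxybenzaldehyde
Product: 2 4-(methoxymethoxy)benzaldehyde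
Conditions: MOMCl (1.3 equiv), i-Pr2NEt (1.6 equiv), CH2Cl2, 0 °C → rt
Reagents that add atoms: chloromethyl methyl ether (MOMCl), COCCl
Why: Williamson-type O-alkylation of the phenol by the reactive α-chloro ether gives a MOM acetal that survives every basic, organometallic and hydride step that follows and is cleaved only by acid at the end.

Step 2
Reactants: 2 4-(methoxymethoxy)benzaldehyde; 3 ethynylmagnesium bromide (HC≡CMgBr, 0.5 M in THF)
Product: 4 rac-1-[4-(methoxymethoxy)phenyl]prop-2-yn-1-ol
Conditions: THF, 0 °C → rt; then aq. NH4Cl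
Reagents that add atoms: none
Why: Grignard 1,2-addition of the acetylide to the aldehyde; the new carbinol centre is formed racemic, which does not matter because it is oxidised away in step 3.

Step 3
Reactants: 4 rac-1-[4-(methoxymethoxy)phenyl]prop-2-yn-1-ol
Product: 5 1-[4-(methoxymethoxy)phenyl]prop-2-yn-1-one
Conditions: activated MnO2 (10 equiv), CH2Cl2, rt; filter through Celite and use at once
Reagents that add atoms: none
Why: MnO2 oxidation is selective for benzylic/propargylic alcohols and gives the terminal ynone under neutral conditions that leave the MOM ether and the alkyne C–H alone.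

Step 4
Reactants: 5 1-[4-(methoxymethoxy)phenyl]prop-2-yn-1-one; 6 dimethyl 3-oxopentanedioate
Product: 9 dimethyl 2-hydroxy-4-[4-(methoxymethoxy)phenyl]benzene-1,3-dicarboxylate, via Michael adduct 7 (not isolated), via aldol adduct 8 (not isolated)
Conditions: 6 (1.1 equiv), NaH (1.1 equiv), THF, 0 °C; add 5 slowly, 0 °C → rt, 12 h; then AcOH (1.2 equiv)
Reagents that add atoms: none
Why: The sodium enolate of the symmetrical β-keto diester adds in a Michael fashion to the unsubstituted β-carbon of the ynone (the fragment-joining C–C bond), the second activated methylene closes the six-membered ring by intramolecular aldol addition to the aryl ketone, and loss of water with enolisation gives the phenol (Michael–aldol benzannulation); because 6 is symmetrical only one regioisomer can form, and the transient stereocentres of 7 and 8 vanish on aromatisation.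

Step 5
Reactants: 9 dimethyl 2-hydroxy-4-[4-(methoxymethoxy)phenyl]benzene-1,3-dicarboxylate
Product: 10 dimethyl 4-[4-(methoxymethoxy)phenyl]-2-{[(trifluoromethyl)sulfonyl]oxy}benzene-1,3-dicarboxylate
Conditions: Tf2O (1.2 equiv), pyridine (3 equiv), CH2Cl2, −78 → 0 °C
Reagents that add atoms: trifluoromethanesulfonic anhydride, O=S(=O)(OS(=O)(=O)C(F)(F)F)C(F)(F)F
Why: O-sulfonylation of the acidic phenol turns the annulation-derived oxygen into a cross-coupling leaving group, and the buffered low-temperature conditions spare the MOM acetal.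

Step 6
Reactants: 2 4-(methoxymethoxy)benzaldehyde
Product: 11 1-ethynyl-4-(methoxymethoxy)benzene
Conditions: dimethyl (1-diazo-2-oxopropyl)phosphonate (1.2 equiv), K2CO3 (2 equiv), MeOH, 0 °C → rt
Reagents that add atoms: dimethyl (1-diazo-2-oxopropyl)phosphonate, CC(=O)C(=[N+]=[N-])P(=O)(OC)OC
Why: Seyferth–Gilbert homologation in its Ohira–Bestmann form converts the aryl aldehyde into the terminal alkyne in one pot under mild carbonate conditions that the MOM ether tolerates.

Step 7
Reactants: 10 dimethyl 4-[4-(methoxymethoxy)phenyl]-2-{[(trifluoromethyl)sulfonyl]oxy}benzene-1,3-dicarboxylate; 11 1-ethynyl-4-(methoxymethoxy)benzene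
Product: 12 dimethyl 4-[4-(methoxymethoxy)phenyl]-2-{[4-(methoxymethoxy)phenyl]ethynyl}benzene-1,3-dicarboxylate
Conditions: Pd(PPh3)2Cl2 (5 mol %), CuI (10 mol %), Et3N (3 equiv), degassed DMF, 60 °C
Reagents that add atoms: none
Why: Sonogashira coupling: the two ortho esters make the aryl triflate electron-poor and fast in oxidative addition to zerovalent palladium, and the linear copper acetylide is small enough to reach the flanked position.

Step 8
Reactants: 12 dimethyl 4-[4-(methoxymethoxy)phenyl]-2-{[4-(methoxymethoxy)phenyl]ethynyl}benzene-1,3-dicarboxylate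
Product: 13 3-(methoxycarbonyl)-4-[4-(methoxymethoxy)phenyl]-2-{[4-(methoxymethoxy)phenyl]ethynyl}benzoic acid
Conditions: LiOH·H2O (1.5 equiv), THF/MeOH/H2O (3:1:1), rt; then 1 M HCl to pH 4 at 0 °C
Reagents that add atoms: lithium hydroxide, [Li+].[OH-]
Why: Site-selective saponification: hydroxide attacks only the ester with one free ortho position, because the ester flanked by both the aryl and the alkynyl group is shielded on both sides and hydrolyses far more slowly, and the first carboxylate formed further deactivates the molecule.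

Step 9
Reactants: 13 3-(methoxycarbonyl)-4-[4-(methoxymethoxy)phenyl]-2-{[4-(methoxymethoxy)phenyl]ethynyl}benzoic acid
Product: 15 methyl 3-(hydroxymethyl)-6-[4-(methoxymethoxy)phenyl]-2-{[4-(methoxymethoxy)phenyl]ethynyl}benzoate, via mixed carbonic anhydride 14 (not isolated)
Conditions: i-BuOCOCl (1.1 equiv), N-methylmorpholine (1.2 equiv), THF, −15 °C; then NaBH4 (2 equiv), THF/H2O, −15 → 0 °C
Reagents that add atoms: none
Why: Activation of the acid as its isobutyl mixed carbonic anhydride followed by NaBH4 reduction gives the benzylic alcohol chemoselectively, since borohydride touches neither the hindered methyl ester nor the alkyne or the MOM ethers.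

Step 10
Reactants: 15 methyl 3-(hydroxymethyl)-6-[4-(methoxymethoxy)phenyl]-2-{[4-(methoxymethoxy)phenyl]ethynyl}benzoate
Product: 16 methyl 3-({[tert-butyl(dimethyl)silyl]oxy}methyl)-6-[4-(methoxymethoxy)phenyl]-2-{[4-(methoxymethoxy)phenyl]ethynyl}benzoate
Conditions: TBSCl (1.2 equiv), imidazole (2 equiv), DMF, rt
Reagents that add atoms: tert-butyldimethylsilyl chloride, CC(C)(C)[Si](C)(C)Cl
Why: Imidazole-promoted silylation of the primary alcohol prevents alkoxide formation (and possible cyclisation onto the neighbouring alkyne) in the organolithium step, and the TBS ether falls off in the final acid step.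

Step 11
Reactants: 17 4-bromophenol
Product: 18 1-bromo-4-(methoxymethoxy)benzene
Conditions: MOMCl (1.3 equiv), i-Pr2NEt (1.6 equiv), CH2Cl2, 0 °C → rt
Reagents that add atoms: chloromethyl methyl ether (MOMCl), COCCl
Why: The same Williamson-type MOM protection as in step 1 gives the precursor of an aryllithium that carries its phenol oxygen in masked form.

Step 12
Reactants: 16 methyl 3-({[tert-butyl(dimethyl)silyl]oxy}methyl)-6-[4-(methoxymethoxy)phenyl]-2-{[4-(methoxymethoxy)phenyl]ethynyl}benzoate; 18 1-bromo-4-(methoxymethoxy)benzene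
Product: 21 [3-({[tert-butyl(dimethyl)silyl]oxy}methyl)-6-[4-(methoxymethoxy)phenyl]-2-{[4-(methoxymethoxy)phenyl]ethynyl}phenyl]bis[4-(methoxymethoxy)phenyl]methanol, via aryllithium 19 (not isolated), via diaryl ketone 20 (not isolated)
Conditions: 18 (4.4 equiv), n-BuLi (4.2 equiv), THF, −78 °C, 30 min; then 16 in THF, −78 → 0 °C; H2O at 0 °C
Reagents that add atoms: none
Why: Bromine–lithium exchange gives the aryllithium, which adds twice to the methyl ester (acyl substitution to the ketone, then 1,2-addition); a small, highly reactive aryllithium in excess is the reagent of choice for a doubly ortho-substituted benzoate, and the carbinol carbon bears two identical aryl groups, so no stereocentre arises.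

Step 13
Reactants: 21 [3-({[tert-butyl(dimethyl)silyl]oxy}methyl)-6-[4-(methoxymethoxy)phenyl]-2-{[4-(methoxymethoxy)phenyl]ethynyl}phenyl]bis[4-(methoxymethoxy)phenyl]methanol
Product: 22 selaginellin, 4-[{3-(hydroxymethyl)-6-(4-hydroxyphenyl)-2-[(4-hydroxyphenyl)ethynyl]phenyl}(4-hydroxyphenyl)methylidene]cyclohexa-2,5-dien-1-one
Conditions: aq. HCl (catalytic, about 0.3 M in the mixture), MeOH/THF (2:1), rt → 45 °C; then pH 7 phosphate buffer
Reagents that add atoms: none
Why: Acid-catalysed solvolysis removes the four MOM acetals and the TBS ether, and the carbinol, now carrying two para-hydroxyphenyl groups, ionises to a stabilised trityl cation that loses a phenolic proton to give the fuchsone-type quinone methide (global deprotection with dehydration); no stereocentre is created.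

**Compound list**
1 | 4-hydroxybenzaldehyde | O=Cc1ccc(O)cc1 | starting material
2 | 4-(methoxymethoxy)benzaldehyde | COCOc1ccc(C=O)cc1 | intermediate
3 | ethynylmagnesium bromide | C#C[Mg]Br | starting material
4 | rac-1-[4-(methoxymethoxy)phenyl]prop-2-yn-1-ol (racemic) | COCOc1ccc(C(O)C#C)cc1 | intermediate
5 | 1-[4-(methoxymethoxy)phenyl]prop-2-yn-1-one | COCOc1ccc(C(=O)C#C)cc1 | intermediate
6 | dimethyl 3-oxopentanedioate | COC(=O)CC(=O)CC(=O)OC | starting material
7 | Michael adduct, dimethyl 2-{(1Z)-3-[4-(methoxymethoxy)phenyl]-3-oxoprop-1-en-1-yl}-3-oxopentanedioate (racemic at C-2, present as sodium enolate, E and Z forms equilibrate and the Z form cyclises; formed in the flask) | COC(=O)CC(=O)C(C(=O)OC)/C=C\C(=O)c1ccc(OCOC)cc1 | intermediate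
8 | aldol adduct, dimethyl 4-hydroxy-4-[4-(methoxymethoxy)phenyl]-2-oxocyclohex-5-ene-1,3-dicarboxylate (mixture of diastereomers; formed in the flask) | COC(=O)C1C=CC(O)(c2ccc(OCOC)cc2)C(C(=O)OC)C1=O | intermediate
9 | dimethyl 2-hydroxy-4-[4-(methoxymethoxy)phenyl]benzene-1,3-dicarboxylate | COC(=O)c1ccc(-c2ccc(OCOC)cc2)c(C(=O)OC)c1O | intermediate
10 | dimethyl 4-[4-(methoxymethoxy)phenyl]-2-{[(trifluoromethyl)sulfonyl]oxy}benzene-1,3-dicarboxylate | COC(=O)c1ccc(-c2ccc(OCOC)cc2)c(C(=O)OC)c1OS(=O)(=O)C(F)(F)F | intermediate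
11 | 1-ethynyl-4-(methoxymethoxy)benzene | C#Cc1ccc(OCOC)cc1 | intermediate
12 | dimethyl 4-[4-(methoxymethoxy)phenyl]-2-{[4-(methoxymethoxy)phenyl]ethynyl}benzene-1,3-dicarboxylate | COC(=O)c1ccc(-c2ccc(OCOC)cc2)c(C(=O)OC)c1C#Cc1ccc(OCOC)cc1 | intermediate
13 | 3-(methoxycarbonyl)-4-[4-(methoxymethoxy)phenyl]-2-{[4-(methoxymethoxy)phenyl]ethynyl}benzoic acid | OC(=O)c1ccc(-c2ccc(OCOC)cc2)c(C(=O)OC)c1C#Cc1ccc(OCOC)cc1 | intermediate
14 | mixed carbonic anhydride of 13 with isobutyl hydrogen carbonate (formed in the flask) | CC(C)COC(=O)OC(=O)c1ccc(-c2ccc(OCOC)cc2)c(C(=O)OC)c1C#Cc1ccc(OCOC)cc1 | intermediate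
15 | methyl 3-(hydroxymethyl)-6-[4-(methoxymethoxy)phenyl]-2-{[4-(methoxymethoxy)phenyl]ethynyl}benzoate | OCc1ccc(-c2ccc(OCOC)cc2)c(C(=O)OC)c1C#Cc1ccc(OCOC)cc1 | intermediate
16 | methyl 3-({[tert-butyl(dimethyl)silyl]oxy}methyl)-6-[4-(methoxymethoxy)phenyl]-2-{[4-(methoxymethoxy)phenyl]ethynyl}benzoate | CC(C)(C)[Si](C)(C)OCc1ccc(-c2ccc(OCOC)cc2)c(C(=O)OC)c1C#Cc1ccc(OCOC)cc1 | intermediate
17 | 4-bromophenol | Oc1ccc(Br)cc1 | starting material
18 | 1-bromo-4-(methoxymethoxy)benzene | COCOc1ccc(Br)cc1 | intermediate
19 | aryllithium, 4-(methoxymethoxy)phenyllithium (formed in the flask) | [Li]c1ccc(OCOC)cc1 | intermediate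
20 | diaryl ketone, [3-({[tert-butyl(dimethyl)silyl]oxy}methyl)-6-[4-(methoxymethoxy)phenyl]-2-{[4-(methoxymethoxy)phenyl]ethynyl}phenyl][4-(methoxymethoxy)phenyl]methanone (formed in the flask) | CC(C)(C)[Si](C)(C)OCc1ccc(-c2ccc(OCOC)cc2)c(C(=O)c2ccc(OCOC)cc2)c1C#Cc1ccc(OCOC)cc1 | intermediate
21 | [3-({[tert-butyl(dimethyl)silyl]oxy}methyl)-6-[4-(methoxymethoxy)phenyl]-2-{[4-(methoxymethoxy)phenyl]ethynyl}phenyl]bis[4-(methoxymethoxy)phenyl]methanol | CC(C)(C)[Si](C)(C)OCc1ccc(-c2ccc(OCOC)cc2)c(C(O)(c2ccc(OCOC)cc2)c2ccc(OCOC)cc2)c1C#Cc1ccc(OCOC)cc1 | intermediate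
22 | selaginellin | O=C1C=CC(=C(c2ccc(O)cc2)c2c(-c3ccc(O)cc3)ccc(CO)c2C#Cc2ccc(O)cc2)C=C1 | target

**Step count**
Total: 13 steps. Longest linear sequence: 11 steps (1 → 2 → 4 → 5 → 9 → 10 → 12 → 13 → 15 → 16 → 21 → 22, that is steps 1, 2, 3, 4, 5, 7, 8, 9, 10, 12 and 13). Steps 6 and 11 make side fragments.

**Three steps most likely to fail, with fallbacks**

Step 12 (double aryllithium addition) is the most exposed. The ester carbon sits between an ortho aryl and an ortho alkynyl group, so the reaction may not start or may stall at the ketone. The fallback sets out from 16 and comes back to the route at 20. i-Bu2AlH (3 equiv, CH2Cl2, −78 → 0 °C) reduces the hindered ester to the benzylic alcohol [3-({[tert-butyl(dimethyl)silyl]oxy}methyl)-6-[4-(methoxymethoxy)phenyl]-2-{[4-(methoxymethoxy)phenyl]ethynyl}phenyl]methanol F1. Dess–Martin periodinane (NaHCO3, CH2Cl2, rt) then gives the aldehyde 3-({[tert-butyl(dimethyl)silyl]oxy}methyl)-6-[4-(methoxymethoxy)phenyl]-2-{[4-(methoxymethoxy)phenyl]ethynyl}benzaldehyde F2, whose carbonyl is far more open than that of the ester. One equivalent of aryllithium 19 (from 18 and n-BuLi, THF, −78 °C) gives the racemic diarylmethanol F3, and a second Dess–Martin oxidation gives ketone 20, now isolated. Ketone 20 is then treated with 19 alone (if needed after transmetallation with anhydrous CeCl3) to give 21, and the route continues with step 13.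

Step 7 (Sonogashira coupling) is second. The triflate lies between two esters, so the amine may cleave it at sulfur and return phenol 9, or copper may dimerise the alkyne. The fallback sets out from 10 and 11 and comes back at 12. Alkyne 11 is heated with Bu3SnOMe (neat, 60 °C, MeOH removed under vacuum) to give tributyl{[4-(methoxymethoxy)phenyl]ethynyl}stannane F4. Stille coupling of 10 with F4 (Pd(PPh3)4 5 mol %, LiCl 3 equiv, 1,4-dioxane, 100 °C) gives 12 with no amine and no copper present.

Step 4 (Michael–aldol benzannulation) is third. The terminal aryl ynone 5 can oligomerise or take up two enolates under NaH before ring closure. The fallback sets out from 5 and comes back at 9. MeOH with catalytic DABCO (rt) adds across the triple bond to give the bench-stable vinylogous ester (E)-3-methoxy-1-[4-(methoxymethoxy)phenyl]prop-2-en-1-one F5. Condensation of F5 with 6 (NaOMe, MeOH, reflux; then AcOH) runs by Michael addition and loss of methoxide to the same adduct 7, which closes through 8 by the same intramolecular aldol condensation to 9.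

**Further compounds**
F1 | step 12 | [3-({[tert-butyl(dimethyl)silyl]oxy}methyl)-6-[4-(methoxymethoxy)phenyl]-2-{[4-(methoxymethoxy)phenyl]ethynyl}phenyl]methanol | CC(C)(C)[Si](C)(C)OCc1ccc(-c2ccc(OCOC)cc2)c(CO)c1C#Cc1ccc(OCOC)cc1
F2 | step 12 | 3-({[tert-butyl(dimethyl)silyl]oxy}methyl)-6-[4-(methoxymethoxy)phenyl]-2-{[4-(methoxymethoxy)phenyl]ethynyl}benzaldehyde | CC(C)(C)[Si](C)(C)OCc1ccc(-c2ccc(OCOC)cc2)c(C=O)c1C#Cc1ccc(OCOC)cc1
F3 | step 12 | rac-[3-({[tert-butyl(dimethyl)silyl]oxy}methyl)-6-[4-(methoxymethoxy)phenyl]-2-{[4-(methoxymethoxy)phenyl]ethynyl}phenyl][4-(methoxymethoxy)phenyl]methanol (racemic) | CC(C)(C)[Si](C)(C)OCc1ccc(-c2ccc(OCOC)cc2)c(C(O)c2ccc(OCOC)cc2)c1C#Cc1ccc(OCOC)cc1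
F4 | step 7 | tributyl{[4-(methoxymethoxy)phenyl]ethynyl}stannane | CCCC[Sn](CCCC)(CCCC)C#Cc1ccc(OCOC)cc1
F5 | step 4 | (E)-3-methoxy-1-[4-(methoxymethoxy)phenyl]prop-2-en-1-one | CO/C=C/C(=O)c1ccc(OCOC)cc1
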